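## Retrosynthetic overview

1. The target comes from its bis(benzyl ether) by hydrogenolysis; both phenols are unmasked last.
2. The γ-lactone is the only ring built. It closes when the hydroxyl freed by reductive removal of a chiral imide auxiliary attacks a benzyl ester; the enolisable C3 is then equilibrated to trans.
3. Key disconnection: the C3–C4 bond, made by oxidative heterocoupling of two enolates. Trivalent iron oxidises the enolate pair so that one α-carbon reacts as an α-carbonyl radical (an enolonium equivalent) and is captured by the other enolate. Two donor α-carbons are joined, and the oxazolidinone sets C4.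
4. The imide comes from O-benzylsyringaldehyde, Meldrum's acid and (S)-4-benzyloxazolidin-2-one; the ester comes from dihydroferulic acid and benzyl bromide.
5. Ring order: both arenes are bought, the auxiliary ring is bought and recovered, and the lactone is formed in the penultimate step.

Assumption: compound 1, 4-(benzyloxy)-3,5-dimethoxybenzaldehyde, is bought as a catalogue compound.

## Route

Step 1
Reactants: 1 4-(benzyloxy)-3,5-dimethoxybenzaldehyde; 2 Meldrum's acid (2,2-dimethyl-1,3-dioxane-4,6-dione)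
Product: 5 3-[4-(benzyloxy)-3,5-dimethoxyphenyl]propanoic acid, via arylidene Meldrum's acid 3 (not isolated), via arylmethyl Meldrum's acid 4 (not isolated)
Conditions: HCO2H/Et3N (5:2), 95–100 °C, 3 h; then aq HCl
Reagents that add atoms: none
Why: Tandem Knoevenagel condensation, conjugate transfer reduction of the arylidene by formate, then hydrolysis–decarboxylation of the Meldrum's acid ring (the water released in the condensation is used up in the hydrolysis) gives the saturated acid in one pot without touching the benzyl ether; no stereocentre is formed.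

Step 2
Reactants: 5 3-[4-(benzyloxy)-3,5-dimethoxyphenyl]propanoic acid; 6 (S)-4-benzyloxazolidin-2-one
Product: 8 (4S)-4-benzyl-3-{3-[4-(benzyloxy)-3,5-dimethoxyphenyl]propanoyl}-1,3-oxazolidin-2-one, via mixed pivalic anhydride 7 (not isolated)
Conditions: t-BuCOCl, Et3N, THF, −20 °C; then LiCl, 6, −20 °C to rt
Reagents that add atoms: none
Why: N-acylation of the oxazolidinone through the mixed pivalic anhydride (LiCl/Et3N activation of the N–H) installs the chiral controller under conditions that cannot epimerise its stereocentre.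

Step 3
Reactants: 9 3-(4-hydroxy-3-methoxyphenyl)propanoic acid (dihydroferulic acid)
Product: 10 benzyl 3-[4-(benzyloxy)-3-methoxyphenyl]propanoate
Conditions: BnBr (2.4 equiv), K2CO3, DMF, 60 °C
Reagents that add atoms: benzyl bromide, BrCc1ccccc1
Why: Double O-alkylation (Williamson etherification of the phenoxide plus SN2 esterification of the carboxylate) protects the phenol and supplies the ester enolate precursor in one operation; no stereocentre is formed.

Step 4
Reactants: 8 (4S)-4-benzyl-3-{3-[4-(benzyloxy)-3,5-dimethoxyphenyl]propanoyl}-1,3-oxazolidin-2-one; 10 benzyl 3-[4-(benzyloxy)-3-methoxyphenyl]propanoate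
Product: 13 benzyl (2RS,3R)-3-{[(4S)-4-benzyl-2-oxo-1,3-oxazolidin-3-yl]carbonyl}-2-[4-(benzyloxy)-3-methoxybenzyl]-4-[4-(benzyloxy)-3,5-dimethoxyphenyl]butanoate, via imide lithium enolate 11 (not isolated), via ester lithium enolate 12 (not isolated)
Conditions: 8 (1.0 equiv), 10 (1.2 equiv), LiN(iPr)2 (2.3 equiv), THF, −78 °C, 30 min; then Fe(acac)3 (2.2 equiv), −78 °C to rt
Reagents that add atoms: none
Why: Oxidative enolate heterocoupling, in which single-electron oxidation of the mixed lithium enolate aggregate by trivalent iron turns one enolate α-carbon into an electrophilic α-carbonyl radical (an enolonium equivalent) that is captured by the second enolate, so two α-carbons that are both natural donors are joined; the chelated Z-imide enolate reacts on the face opposite the auxiliary benzyl group (Evans-type facial control), setting the future C4 as R, while the ester-side centre forms as a mixture that is corrected in step 5.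

Step 5
Reactants: 13 benzyl (2RS,3R)-3-{[(4S)-4-benzyl-2-oxo-1,3-oxazolidin-3-yl]carbonyl}-2-[4-(benzyloxy)-3-methoxybenzyl]-4-[4-(benzyloxy)-3,5-dimethoxyphenyl]butanoate
Product: 16 (3R,4R)-3-[4-(benzyloxy)-3-methoxybenzyl]-4-[4-(benzyloxy)-3,5-dimethoxybenzyl]dihydrofuran-2(3H)-one, via hydroxy ester 14 (not isolated), via cis-lactone epimer 15 (not isolated)
Conditions: NaBH4 (3 equiv), THF/H2O (3:1), 0 °C to rt; 1 M HCl work-up; then DBU (0.5 equiv), toluene, 80 °C
Reagents that add atoms: none
Why: Borohydride reduces only the activated exocyclic imide carbonyl (reductive auxiliary cleavage, ester untouched), the freed γ-hydroxyl closes onto the benzyl ester (lactonisation), and DBU equilibrates the enolisable C3 to the thermodynamically preferred trans-3,4-disubstituted lactone, which fixes C3 as R while the non-enolisable C4 (R) is untouched.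

Step 6
Reactants: 16 (3R,4R)-3-[4-(benzyloxy)-3-methoxybenzyl]-4-[4-(benzyloxy)-3,5-dimethoxybenzyl]dihydrofuran-2(3H)-one
Product: 17 (3R,4R)-4-(4-hydroxy-3,5-dimethoxybenzyl)-3-(4-hydroxy-3-methoxybenzyl)dihydrofuran-2(3H)-one (target)
Conditions: H2 (1 atm), 10% Pd/C, EtOAc/EtOH, rt
Reagents that add atoms: none
Why: Hydrogenolysis of the two aryl benzyl ethers over Pd/C under neutral conditions leaves the lactone, the aryl methyl ethers and both stereocentres untouched.

## Compound list

1 | 4-(benzyloxy)-3,5-dimethoxybenzaldehyde | COc1cc(C=O)cc(OC)c1OCc1ccccc1 | starting material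
2 | Meldrum's acid (2,2-dimethyl-1,3-dioxane-4,6-dione) | CC1(C)OC(=O)CC(=O)O1 | starting material
3 | 5-[4-(benzyloxy)-3,5-dimethoxybenzylidene]-2,2-dimethyl-1,3-dioxane-4,6-dione | COc1cc(C=C2C(=O)OC(C)(C)OC2=O)cc(OC)c1OCc1ccccc1 | intermediate
4 | 5-[4-(benzyloxy)-3,5-dimethoxybenzyl]-2,2-dimethyl-1,3-dioxane-4,6-dione | COc1cc(CC2C(=O)OC(C)(C)OC2=O)cc(OC)c1OCc1ccccc1 | intermediate
5 | 3-[4-(benzyloxy)-3,5-dimethoxyphenyl]propanoic acid | COc1cc(CCC(=O)O)cc(OC)c1OCc1ccccc1 | intermediate
6 | (S)-4-benzyloxazolidin-2-one | O=C1N[C@@H](Cc2ccccc2)CO1 | starting material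
7 | 3-[4-(benzyloxy)-3,5-dimethoxyphenyl]propanoic pivalic anhydride | COc1cc(CCC(=O)OC(=O)C(C)(C)C)cc(OC)c1OCc1ccccc1 | intermediate
8 | (4S)-4-benzyl-3-{3-[4-(benzyloxy)-3,5-dimethoxyphenyl]propanoyl}-1,3-oxazolidin-2-one | COc1cc(CCC(=O)N2[C@@H](Cc3ccccc3)COC2=O)cc(OC)c1OCc1ccccc1 | intermediate
9 | 3-(4-hydroxy-3-methoxyphenyl)propanoic acid | COc1cc(CCC(=O)O)ccc1O | starting material
10 | benzyl 3-[4-(benzyloxy)-3-methoxyphenyl]propanoate | COc1cc(CCC(=O)OCc2ccccc2)ccc1OCc1ccccc1 | intermediate
11 | lithium (Z)-enolate of 8 (O–Li cis to the arylmethyl group) | COc1cc(C/C=C(\O[Li])N2[C@@H](Cc3ccccc3)COC2=O)cc(OC)c1OCc1ccccc1 | intermediate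
12 | lithium enolate of 10 (O–Li trans to the arylmethyl group) | COc1cc(C/C=C(/O[Li])OCc2ccccc2)ccc1OCc1ccccc1 | intermediate
13 | benzyl (2RS,3R)-3-{[(4S)-4-benzyl-2-oxo-1,3-oxazolidin-3-yl]carbonyl}-2-[4-(benzyloxy)-3-methoxybenzyl]-4-[4-(benzyloxy)-3,5-dimethoxyphenyl]butanoate (C2 epimers) | COc1cc(CC(C(=O)OCc2ccccc2)[C@@H](Cc2cc(OC)c(OCc3ccccc3)c(OC)c2)C(=O)N2[C@@H](Cc3ccccc3)COC2=O)ccc1OCc1ccccc1 | intermediate
14 | benzyl (2RS,3R)-2-[4-(benzyloxy)-3-methoxybenzyl]-3-[4-(benzyloxy)-3,5-dimethoxybenzyl]-4-hydroxybutanoate (C2 epimers) | COc1cc(CC(C(=O)OCc2ccccc2)[C@@H](Cc2cc(OC)c(OCc3ccccc3)c(OC)c2)CO)ccc1OCc1ccccc1 | intermediate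
15 | (3S,4R)-3-[4-(benzyloxy)-3-methoxybenzyl]-4-[4-(benzyloxy)-3,5-dimethoxybenzyl]dihydrofuran-2(3H)-one (cis) | COc1cc(C[C@@H]2C(=O)OC[C@@H]2Cc2cc(OC)c(OCc3ccccc3)c(OC)c2)ccc1OCc1ccccc1 | intermediate
16 | (3R,4R)-3-[4-(benzyloxy)-3-methoxybenzyl]-4-[4-(benzyloxy)-3,5-dimethoxybenzyl]dihydrofuran-2(3H)-one (trans) | COc1cc(C[C@H]2C(=O)OC[C@@H]2Cc2cc(OC)c(OCc3ccccc3)c(OC)c2)ccc1OCc1ccccc1 | intermediate
17 | (3R,4R)-4-(4-hydroxy-3,5-dimethoxybenzyl)-3-(4-hydroxy-3-methoxybenzyl)dihydrofuran-2(3H)-one | COc1cc(C[C@H]2C(=O)OC[C@@H]2Cc2cc(OC)c(O)c(OC)c2)ccc1O | target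

## Step count and risks

Total steps: 6. Longest linear sequence: 5 (steps 1, 2, 4, 5, 6; 1 → 5 → 8 → 13 → 16 → 17).

Most likely to fail, in order:

**Step 4 (oxidative heterocoupling).** Risks are homodimer formation from either enolate, a modest yield (roughly 40–60% would be a good result), Claisen-type loss of the benzyl ester enolate on warming, and erosion of facial control if the bond forms outside the chelated enolate. The fallback sets out from 8 and comes back at 16. The sodium enolate of 8 (NaN(SiMe3)2, THF, −78 °C) is alkylated with tert-butyl bromoacetate, an α-halo ester that serves as the acceptor at the α-carbon, to give tert-butyl (3R)-3-{[(4S)-4-benzyl-2-oxo-1,3-oxazolidin-3-yl]carbonyl}-4-[4-(benzyloxy)-3,5-dimethoxyphenyl]butanoate F1. LiBH4 (THF/MeOH, 0 °C) removes the auxiliary to give tert-butyl (3R)-4-[4-(benzyloxy)-3,5-dimethoxyphenyl]-3-(hydroxymethyl)butanoate F2. TFA/CH2Cl2 closes it to (4R)-4-[4-(benzyloxy)-3,5-dimethoxybenzyl]dihydrofuran-2(3H)-one F3. The lithium enolate of F3 (LiN(SiMe3)2, THF, −78 °C) is alkylated anti to the C4 substituent with 4-(benzyloxy)-3-methoxybenzyl bromide F4, made from commercial 4-(benzyloxy)-3-methoxybenzyl alcohol with PBr3, giving trans-lactone 16 directly. This costs three more steps and no longer uses 10.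

**Step 5 (reduction, lactonisation, equilibration).** Risks are endocyclic opening of the hindered imide, over-reduction of the newly formed lactone, and incomplete cis-to-trans equilibration. The fallback sets out from 13 and comes back at 14. LiOH/H2O2 (THF/H2O, 0 °C) cleaves the auxiliary hydrolytically to (2R,3RS)-4-(benzyloxy)-2-[4-(benzyloxy)-3,5-dimethoxybenzyl]-3-[4-(benzyloxy)-3-methoxybenzyl]-4-oxobutanoic acid F5. BH3·SMe2 (THF, 0 °C) then reduces the free carboxylic acid in the presence of the benzyl ester to hydroxy ester 14, which is lactonised and equilibrated with DBU as in step 5.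

**Step 1 (one-pot reductive Knoevenagel–decarboxylation).** Risks are incomplete formate reduction of the electron-rich arylidene and incomplete decarboxylation. The fallback sets out from 1 and comes back at 5. Knoevenagel–Doebner condensation with malonic acid (pyridine, piperidine cat., 90 °C) passes through 2-[4-(benzyloxy)-3,5-dimethoxybenzylidene]malonic acid F6, which decarboxylates in the flask to (E)-3-[4-(benzyloxy)-3,5-dimethoxyphenyl]prop-2-enoic acid F7. Diimide reduction (p-toluenesulfonyl hydrazide, NaOAc, THF/H2O, reflux) then saturates the alkene without touching the benzyl ether and gives 5.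

## Further compounds

F1 | step 4 | tert-butyl (3R)-3-{[(4S)-4-benzyl-2-oxo-1,3-oxazolidin-3-yl]carbonyl}-4-[4-(benzyloxy)-3,5-dimethoxyphenyl]butanoate | CC(C)(C)OC(=O)C[C@@H](Cc1cc(OC)c(OCc2ccccc2)c(OC)c1)C(=O)N1[C@@H](Cc2ccccc2)COC1=O
F2 | step 4 | tert-butyl (3R)-4-[4-(benzyloxy)-3,5-dimethoxyphenyl]-3-(hydroxymethyl)butanoate | CC(C)(C)OC(=O)C[C@@H](Cc1cc(OC)c(OCc2ccccc2)c(OC)c1)CO
F3 | step 4 | (4R)-4-[4-(benzyloxy)-3,5-dimethoxybenzyl]dihydrofuran-2(3H)-one | O=C1C[C@@H](Cc2cc(OC)c(OCc3ccccc3)c(OC)c2)CO1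
F4 | step 4 | 4-(benzyloxy)-3-methoxybenzyl bromide | COc1cc(CBr)ccc1OCc1ccccc1
F5 | step 5 | (2R,3RS)-4-(benzyloxy)-2-[4-(benzyloxy)-3,5-dimethoxybenzyl]-3-[4-(benzyloxy)-3-methoxybenzyl]-4-oxobutanoic acid | COc1cc(CC(C(=O)OCc2ccccc2)[C@@H](Cc2cc(OC)c(OCc3ccccc3)c(OC)c2)C(=O)O)ccc1OCc1ccccc1
F6 | step 1 | 2-[4-(benzyloxy)-3,5-dimethoxybenzylidene]malonic acid | COc1cc(C=C(C(=O)O)C(=O)O)cc(OC)c1OCc1ccccc1
F7 | step 1 | (E)-3-[4-(benzyloxy)-3,5-dimethoxyphenyl]prop-2-enoic acid | COc1cc(/C=C/C(=O)O)cc(OC)c1OCc1ccccc1
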